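A small part of the substrate charge was what remained to feed the open intermediate, the resting state of this flask, once the dawn readings topped out. At 0.833 min substrate read 6.1% and open intermediate 94.4%. With the lowest substrate reading, 5.0%, as floor, I counted a reserve of 1.1 percentage points.

- dawn: substrate 0.25 M; solid partner 1.5 equiv; the very flask that is asked about, followed so far
- flask: substrate 0.25 M; solid partner 1.50 equiv; time 8.0 min

dawn run (percent of the substrate charged)

| time / min | open intermediate / % | target / % | substrate / % |
|---|---|---|---|
| 0.200 | 80.2 | 0.3 | 19.3 |
| 0.333 | 90.3 | 0 | 9.1 |
| 0.500 | 93.0 | 0 | 6.5 |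
| 0.833 | 94.4 | 0.4 | 6.1 |
| 1.33 | 93.9 | 0.1 | 5.5 |
| 2.50 | 93.2 | 1.6 | 5.0 |
| 4.00 | 90.8 | 3.4 | 5.8 |

(standard deviation of a reading: 0.3 percentage points)

- solid partner is a solid; its amount is given per volume of the solution
- at the start none of the solid partner is in solution

* when, up to 8.0 min, the flask holds most open intermediate
* the amount of open intermediate, in percent of the substrate charged, at that time

I turned the question round. For this flask to hold most at 8.0 min, I reckoned, the mean loss to target had to stay under the reserve spread over the remaining time, 0.00153 min⁻¹ of the charge. The last two target readings give 0.0120 min⁻¹; this slope, the mean leak, replaces the curve by a straight line. It stands 7.84 times above the limit, so I put the peak at the top reading and ran the line on to 85.8% at the end.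

The forecast gave 1 min (0.6 min to 1.6 min) and 94.3% (93.8% to 94.9%), later than my 0.833 min, holding that “only the slow leak to target pulls it down”.

The flask peaked at 0.805 min with 94.3%, earlier than forecast.

    substrate ⇌ open intermediate (K = 17.0, k = 0.150 s⁻¹)
    fresh partner → second intermediate (k = 0.00870 s⁻¹)
    open intermediate + second intermediate → target (k = 0.0850 M⁻¹ s⁻¹)
    solid partner ⇌ fresh partner, rate k4*(cs4 - [fresh partner]) while solid is left; crystals form when [fresh partner] > cs4 (solubility = 15.0 mM, k = 0.0110 s⁻¹)

At the end this flask held 84.1%, which is 1.7 points under my line. Target gained 0.0170 min⁻¹ of the charge over the second half, more than the mean leak of 0.0120 min⁻¹. The neighbour flask took 0.380 equiv of solid partner, a quarter of this charge, and peaked at 94.3%. The same line over the same span gives it 85.7%. It held 84.1% at the end, with 67% of its solid partner still there, solid or dissolved.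

Readings and results stem from a simulated flask for substances that don't exist, noise included.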